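Amounts first: the flask, which is the midnight run carried on to 80 min, holds 1.5 M of starting material and 300 mM of free catalyst.

| setting | midnight | summer | flask |
|---|---|---|---|
| starting material | 1.5 M | 1.5 M | 1.5 M |
| second substrate | 1.5 M | 1 M | 1.50 M |
| free catalyst | 300 mM | 300 mM | 300 mM |
| remark | the very flask that is asked about, followed so far | run made earlier |  |
| time |  |  | 80 min |

| run | time / min | target / % | uncatalysed product / % |
|---|---|---|---|
| midnight | 1.33 | 21.9 | 8.5 |
| midnight | 4.00 | 49.4 | 18.2 |
| midnight | 6.00 | 62.6 | 19.8 |
| midnight | 10.0 | 70.7 | 24.0 |
| midnight | 15.0 | 72.7 | 25.4 |
| summer | 3.00 | 44.0 | 14.8 |
| summer | 8.00 | 68.7 | 22.7 |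
| summer | 15.0 | 74.8 | 22.6 |
| summer | 25.0 | 76.0 | 24.3 |
| summer | 30.0 | 76.5 | 24.2 |

(readings scatter by 1 percentage point)

- in percentages every species weighs as the starting material in it: one spent catalyst counts as two
- the numbers in the tables scatter with a standard deviation of 1 percentage point
- steps thought possible: starting material -> uncatalysed product; 2 second substrate -> self-condensation product; catalyst intermediate B -> free catalyst + second product; catalyst intermediate A -> free catalyst + target; starting material + free catalyst <-> catalyst intermediate A; second substrate + free catalyst <-> catalyst intermediate B; catalyst intermediate A + target -> spent catalyst
- the reaction counts as stopped when no species that holds the starting material changes by six tenths of a point or more over the second half of the time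

1. at 80 min, what has stopped the reaction, if anything has (no working catalyst is left / all of the starting material has reacted / it is still moving / forward and back rates have come level)
2. amount of target at 80 min, in percent of the starting material charged
3. amount of uncatalysed product at 80 min, in percent of the starting material charged

Follow one molecule of starting material. It either goes by itself to uncatalysed product, or it binds free catalyst and may leave as target. Both paths are first order in [starting material], so that amount cancels from the odds between them.

Now test the time. Read the uncatalysed rate constant from the first midnight reading, 0.0762 min⁻¹. Over 80 min that path by itself leaves 0.225 % of the starting material, so expect it to be used up.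

Second substrate needs no correction, since the flask has the midnight charge.

Know [free catalyst] well. Take the odds to scale with it, and a relative error there moves the target share, as a fraction of the starting material charged, by 0.192 of that error.

So read the number: target over uncatalysed product at the last midnight reading is 2.86, with the scatter of the readings. Divide by the catalyst charge to get the fork odds per molar of catalyst, 9.54 M⁻¹, a selectivity factor, for the midnight charges of starting material and second substrate. Then the flask ends near 74.1 % target and 25.9 % uncatalysed product.

The forecast, which stands 0.40 percentage points below my reckoning in uncatalysed product, says: all of the starting material has reacted, with 74.2 % target and 25.5 % uncatalysed product: “All of it has reacted, and both products are stable plateaus.”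

The flask gives: all of the starting material has reacted, with 74.0 % target and 24.6 % uncatalysed product.

    starting material → uncatalysed product (k = 0.00120 s⁻¹)
    2 second substrate → self-condensation product (k = 5.30 × 10⁻⁴ M⁻¹ s⁻¹)
    catalyst intermediate B → free catalyst + second product (k = 0.0650 s⁻¹)
    catalyst intermediate A → free catalyst + target (k = 0.250 s⁻¹)
    starting material + free catalyst ⇌ catalyst intermediate A (K = 0.600 M⁻¹, k = 0.0170 M⁻¹ s⁻¹)
    second substrate + free catalyst ⇌ catalyst intermediate B (K = 42.0 M⁻¹, k = 0.0190 M⁻¹ s⁻¹)
    catalyst intermediate A + target → spent catalyst (k = 0.00420 M⁻¹ s⁻¹)

Uncatalysed product lies 1.3 points below the reckoned share, and spent catalyst, 3.50 % of the catalyst and counted double, holds 1.40 % of the starting material. Take the same flask with 0.075 M of free catalyst: the fork odds give 0.715, hence 41.7 % target, and that neighbour flask stands at 42.5 %.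

(The readings come from a simulation on assumed constants; the scatter is artificial.)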